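**Plan**

- Retrosynthesis: the ferulate ester C–O bond is cut first. Then the two aryl bonds of the pyran ring, C4–C4a and O1–C8a (chromene numbering), are cut together, giving 1-(4-iodo-3-methoxyphenyl)ethanone and a (Z)-bromoalkenyl tertiary carbinol. The carbinol is cut at C3=C4 (Wittig) and traced back to (R)-2-methylglycidol.
- Enabling feature: in the benzene ring, C8a lies between C8 (OMe, a blocked ortho site) and C4a (the only free ortho C–H). O1 sits on the fully substituted C2, which has no carbinol hydrogen, and C3=C4 is cis inside the pyran ring. This is the pattern for a palladium/norbornene ortho C–H alkenylation with ipso C–O termination.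
- Forward: the C2 side chain is built from the epoxide (steps 1–3) and the aryl iodide is made (step 4). The pyran ring is closed onto the purchased benzene ring in step 5. Then the PMB group is removed, the protected ferulate is attached and the phenol is freed (steps 6–8).
- Stereochemistry: the only stereocentre (C2, R) is bought with (R)-2-methylglycidol, and no bond to it is made or broken. The ring alkene geometry comes from the Z-selective Wittig step, and the E-cinnamate from the purchased acid.

Key step: step 5

Remark on the chemistry: the aniline 5 and the acid 10 are taken to be catalogue compounds; PMB = 4-methoxybenzyl.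

**Route**

Step 1
Reactants: 1 (R)-2-methylglycidol
Product: 2 (2R)-3-[(4-methoxyphenyl)methoxy]-2-methylpropane-1,2-diol
Conditions: 4-methoxybenzyl alcohol (4 equiv), NaH (0.2 equiv), DMF, 60 °C, slow addition of 1
Reagents that add atoms: 4-methoxybenzyl alcohol, COc1ccc(CO)cc1
Why: Base-catalysed SN2 epoxide opening by the benzylic alkoxide should occur at the unsubstituted CH2, so no bond to the stereocentre is touched (a Payne shift of 1 is degenerate and returns the same enantiomer) and the CH2OH arm of 1 remains as the arm to be oxidised.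

Step 2
Reactants: 2 (2R)-3-[(4-methoxyphenyl)methoxy]-2-methylpropane-1,2-diol
Product: 3 (2S)-2-hydroxy-3-[(4-methoxyphenyl)methoxy]-2-methylpropanal
Conditions: (COCl)2, DMSO, CH2Cl2, −78 °C; then Et3N, −78 → 0 °C; used crude
Reagents that add atoms: none
Why: Swern oxidation should convert only the primary alcohol, since the tertiary carbinol has no hydrogen to lose, and the low temperature and immediate use limit dimerisation of the α-hydroxy aldehyde (the descriptor changes by priority only).

Step 3
Reactants: 3 (2S)-2-hydroxy-3-[(4-methoxyphenyl)methoxy]-2-methylpropanal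
Product: 4 (2R,3Z)-4-bromo-1-[(4-methoxyphenyl)methoxy]-2-methylbut-3-en-2-ol
Conditions: BrCH2PPh3Br (2.6 equiv), KOtBu (2.5 equiv), THF, −78 °C; then 3, −78 → −20 °C
Reagents that add atoms: (bromomethyl)triphenylphosphonium bromide, BrC[P+](c1ccccc1)(c1ccccc1)c1ccccc1.[Br-]
Why: Wittig olefination with the non-stabilised bromomethylene ylide is kinetically Z-selective at low temperature, the surplus ylide absorbs the tertiary hydroxyl proton, and the minor E isomer should be separable by chromatography.

Step 4
Reactants: 5 1-(4-amino-3-methoxyphenyl)ethan-1-one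
Product: 7 1-(4-iodo-3-methoxyphenyl)ethan-1-one, via 4-acetyl-2-methoxybenzenediazonium chloride 6 (not isolated)
Conditions: NaNO2, aq. HCl, 0 °C; then KI, 0 °C → rt
Reagents that add atoms: potassium iodide (KI), [K+].[I-] (iodine of 7); NaNO2, [Na+].[O-]N=O, and HCl, Cl (outer nitrogen and chloride of intermediate 6 only)
Why: Sandmeyer-type iododediazoniation replaces the amino group by iodine at the same carbon (para to acetyl, ortho to OMe) without copper, and the aryl methyl ketone is inert in cold aqueous acid.

Step 5
Reactants: 4 (2R,3Z)-4-bromo-1-[(4-methoxyphenyl)methoxy]-2-methylbut-3-en-2-ol; 7 1-(4-iodo-3-methoxyphenyl)ethan-1-one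
Product: 8 1-[(2R)-8-methoxy-2-{[(4-methoxyphenyl)methoxy]methyl}-2-methyl-2H-chromen-6-yl]ethan-1-one
Conditions: Pd(OAc)2 (10 mol%), tri(2-furyl)phosphine (20 mol%), norbornene (1 equiv), K2CO3 (3 equiv), DMF, 100 °C
Reagents that add atoms: none
Why: Proposed new method: zerovalent palladium inserts into the C–I bond of 7, norbornene inserts syn, and the ring is palladated at its only free ortho C–H (the other ortho site carries OMe) to give the aryl-norbornyl palladacycle; the Z-alkenyl bromide 4, guided by its cis alkoxide, then adds oxidatively to this divalent palladium centre and C(sp2)–C(sp2) reductive elimination from tetravalent palladium makes the aryl–C4 bond with retention of the Z geometry. The two ortho substituents (OMe and the new alkenyl group) then force β-carbon elimination of norbornene, and the aryl–palladium alkoxide closes the pyran ring by C(aryl)–O reductive elimination out of a seven-membered oxapalladacycle, formally a 6-exo attack of O1 on the ipso carbon C8a. The closest known reaction type is the Catellani ortho-arylation of ortho-substituted aryl iodides with 2-bromobenzylic tertiary alcohols that ends in ipso C–O closure to 6H-dibenzopyrans (and the related aryl iodide/epoxide annulation to dihydrobenzofurans); here a Z-alkenyl bromide takes the place of the aryl bromide. No stereocentre is formed: C2 comes in from 1 with no bond to it made or broken, and the cis alkene that the ring requires is the Z geometry of 4. The step needs first oxidative addition at C–I (secured by the more reactive, acetyl-activated aryl iodide), ortho alkenylation before ipso termination (secured by fast norbornene insertion and the ortho OMe group), and C–O closure instead of β-hydride loss (secured by the fully substituted, geminally disubstituted carbinol carbon).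

Step 6
Reactants: 8 1-[(2R)-8-methoxy-2-{[(4-methoxyphenyl)methoxy]methyl}-2-methyl-2H-chromen-6-yl]ethan-1-one
Product: 9 1-[(2R)-2-(hydroxymethyl)-8-methoxy-2-methyl-2H-chromen-6-yl]ethan-1-one
Conditions: DDQ (1.3 equiv), CH2Cl2/pH 7 buffer, 0 °C → rt
Reagents that add atoms: none
Why: Oxidative PMB ether cleavage by DDQ acts on the electron-rich benzylic position only, while the chromene has no hydrogen at C2 and an acetyl-deactivated aryl ring and should be untouched.

Step 7
Reactants: 9 1-[(2R)-2-(hydroxymethyl)-8-methoxy-2-methyl-2H-chromen-6-yl]ethan-1-one; 10 (E)-3-(4-acetoxy-3-methoxyphenyl)prop-2-enoic acid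
Product: 11 [(2R)-6-acetyl-8-methoxy-2-methyl-2H-chromen-2-yl]methyl (E)-3-(4-acetoxy-3-methoxyphenyl)prop-2-enoate
Conditions: DCC (1.3 equiv), DMAP (0.2 equiv), CH2Cl2, 0 °C → rt
Reagents that add atoms: none
Why: Steglich esterification acylates the neopentyl-type primary alcohol at the activated carbonyl (no substitution at the hindered carbon is needed), and the acetate mask keeps the phenol of the acid from being acylated.

Step 8
Reactants: 11 [(2R)-6-acetyl-8-methoxy-2-methyl-2H-chromen-2-yl]methyl (E)-3-(4-acetoxy-3-methoxyphenyl)prop-2-enoate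
Product: 12 [(2R)-6-acetyl-8-methoxy-2-methyl-2H-chromen-2-yl]methyl (E)-3-(4-hydroxy-3-methoxyphenyl)prop-2-enoate
Conditions: pyrrolidine (3 equiv), CH2Cl2, 0 °C
Reagents that add atoms: none
Why: Chemoselective aminolysis of the aryl acetate should remove only the acetyl group, because the phenolic ester is far more electrophilic than the hindered, conjugated alkyl cinnamate, and the ketone is inert under these conditions.

**Compound list**

1 | (R)-2-methylglycidol, [(2R)-2-methyloxiran-2-yl]methanol | OC[C@]1(C)CO1 | starting material
2 | (2R)-3-[(4-methoxyphenyl)methoxy]-2-methylpropane-1,2-diol | COc1ccc(COC[C@@](O)(C)CO)cc1 | intermediate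
3 | (2S)-2-hydroxy-3-[(4-methoxyphenyl)methoxy]-2-methylpropanal | COc1ccc(COC[C@@](O)(C)C=O)cc1 | intermediate
4 | (2R,3Z)-4-bromo-1-[(4-methoxyphenyl)methoxy]-2-methylbut-3-en-2-ol | COc1ccc(COC[C@@](O)(C)/C=C\Br)cc1 | intermediate
5 | 1-(4-amino-3-methoxyphenyl)ethan-1-one | CC(=O)c1ccc(N)c(OC)c1 | starting material
6 | 4-acetyl-2-methoxybenzenediazonium chloride | CC(=O)c1ccc([N+]#N)c(OC)c1.[Cl-] | intermediate
7 | 1-(4-iodo-3-methoxyphenyl)ethan-1-one | CC(=O)c1ccc(I)c(OC)c1 | intermediate
8 | 1-[(2R)-8-methoxy-2-{[(4-methoxyphenyl)methoxy]methyl}-2-methyl-2H-chromen-6-yl]ethan-1-one | COc1ccc(COC[C@@]2(C)C=Cc3cc(C(C)=O)cc(OC)c3O2)cc1 | intermediate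
9 | 1-[(2R)-2-(hydroxymethyl)-8-methoxy-2-methyl-2H-chromen-6-yl]ethan-1-one | OC[C@@]2(C)C=Cc3cc(C(C)=O)cc(OC)c3O2 | intermediate
10 | (E)-3-(4-acetoxy-3-methoxyphenyl)prop-2-enoic acid (4-O-acetylferulic acid) | CC(=O)Oc1ccc(/C=C/C(=O)O)cc1OC | starting material
11 | [(2R)-6-acetyl-8-methoxy-2-methyl-2H-chromen-2-yl]methyl (E)-3-(4-acetoxy-3-methoxyphenyl)prop-2-enoate | COc1cc(/C=C/C(=O)OC[C@@]2(C)C=Cc3cc(C(C)=O)cc(OC)c3O2)ccc1OC(C)=O | intermediate
12 | [(2R)-6-acetyl-8-methoxy-2-methyl-2H-chromen-2-yl]methyl (E)-3-(4-hydroxy-3-methoxyphenyl)prop-2-enoate | COc1cc(/C=C/C(=O)OC[C@@]2(C)C=Cc3cc(C(C)=O)cc(OC)c3O2)ccc1O | target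

**Totals and risks**

Total step count: 8. Longest linear sequence: 7 (steps 1, 2, 3, 5, 6, 7, 8).

Steps most likely to fail:

1. Step 5 (proposed new method). Zerovalent palladium may insert into the alkenyl C–Br bond in competition with the aryl C–I bond. The Z-bromide may lose HBr by base-induced anti elimination at 100 °C. The aryl palladium species may terminate at the ipso carbon before the ortho C–H is alkenylated, and β-carbon cleavage at the tertiary alkoxide may drain material. The fallback uses known chemistry, sets out from 4 and comes back at 8. Purchased 1-(4-fluoro-3-methoxyphenyl)ethan-1-one is borylated at the C–H flanked by F and H (B2pin2, [Ir(OMe)(cod)]2, 4,4'-di-tert-butyl-2,2'-bipyridine, THF, 60 °C; sterically controlled C–H borylation) to give 1-[4-fluoro-3-methoxy-5-(4,4,5,5-tetramethyl-1,3,2-dioxaborolan-2-yl)phenyl]ethan-1-one F1. Suzuki–Miyaura coupling of 4 with F1 (PdCl2(dppf), K3PO4, dioxane/H2O, 60 °C), with retention of the Z geometry, should give 1-{4-fluoro-3-[(1Z,3R)-3-hydroxy-4-[(4-methoxyphenyl)methoxy]-3-methylbut-1-en-1-yl]-5-methoxyphenyl}ethan-1-one F2. Intramolecular SNAr of the tertiary alkoxide on the fluoride para to the acetyl group (Cs2CO3, DMF, 80 °C) then closes the pyran ring to 8.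

2. Step 3. The Z/E selectivity of the bromomethylenation may erode, and the free α-hydroxy aldehyde may undergo base-induced α-ketol rearrangement or self-condensation during ylide addition. The fallback sets out from 3 and comes back at 4. Corey–Fuchs dibromo-olefination (CBr4, PPh3, CH2Cl2, 0 °C) should give (2R)-4,4-dibromo-1-[(4-methoxyphenyl)methoxy]-2-methylbut-3-en-2-ol F3. Hydrodebromination with Bu3SnH and catalytic Pd(PPh3)4 (toluene, rt) removes selectively the bromine trans to the carbinol substituent and leaves the Z-bromide 4 as a single geometric isomer.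

3. Step 1. The alkoxide of the substrate itself may attack a second epoxide molecule (oligomerisation) in competition with the intermolecular attack of the PMB alkoxide. The fallback sets out from 1 and comes back at 2. Tritylation of 1 (TrCl, Et3N, DMAP, CH2Cl2) gives (2S)-2-methyl-2-[(triphenylmethoxy)methyl]oxirane F4, which has no free hydroxyl. Opening with 4-methoxybenzyl alcohol/NaH (DMF, 60 °C) at the CH2 gives (2S)-1-[(4-methoxyphenyl)methoxy]-2-methyl-3-(triphenylmethoxy)propan-2-ol F5. Mild acid methanolysis of the trityl ether (TsOH cat., MeOH/CH2Cl2, rt) returns diol 2; the trityl group cannot migrate, so the two arms stay differentiated.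

**Further compounds**

F1 | step 5 | 1-[4-fluoro-3-methoxy-5-(4,4,5,5-tetramethyl-1,3,2-dioxaborolan-2-yl)phenyl]ethan-1-one | CC(=O)c1cc(OC)c(F)c(B2OC(C)(C)C(C)(C)O2)c1
F2 | step 5 | 1-{4-fluoro-3-[(1Z,3R)-3-hydroxy-4-[(4-methoxyphenyl)methoxy]-3-methylbut-1-en-1-yl]-5-methoxyphenyl}ethan-1-one | COc1ccc(COC[C@@](O)(C)/C=C\c2cc(C(C)=O)cc(OC)c2F)cc1
F3 | step 3 | (2R)-4,4-dibromo-1-[(4-methoxyphenyl)methoxy]-2-methylbut-3-en-2-ol | COc1ccc(COC[C@@](O)(C)C=C(Br)Br)cc1
F4 | step 1 | (2S)-2-methyl-2-[(triphenylmethoxy)methyl]oxirane | C(OC[C@]1(C)CO1)(c1ccccc1)(c1ccccc1)c1ccccc1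
F5 | step 1 | (2S)-1-[(4-methoxyphenyl)methoxy]-2-methyl-3-(triphenylmethoxy)propan-2-ol | COc1ccc(COC[C@@](O)(C)COC(c2ccccc2)(c2ccccc2)c2ccccc2)cc1
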